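Remark on the chemistry: rings are lettered A to E in the order of the SMILES string, and C1 of rings B to E is the carbon bearing the ether oxygen toward the preceding ring. Aldehydes 14 and 18 and iodide 22 are assumed to be purchasable building blocks.

## Analysis of the target

The target (C30H22O15) is a linear pentamer of phloroglucinol: five benzene rings joined by four diaryl ether oxygens, with eleven free phenolic hydroxyls and no carbon substituent. Ring A is a 3,5-dihydroxyphenyl ether, rings B and D are 1,2,3,5-tetraoxygenated with vicinal ether oxygens at C1 and C6 and hydroxyls at C2 and C4, ring C has its ether oxygens para (C1, C4) with hydroxyls at C2 and C6, and ring E is a 2,4,6-trihydroxyphenyl group. There are no stereocentres, so the only selectivity problem is the placement of oxygen on each ring. The free polyphenol is sensitive to air and base, because rings B, C and D are hydroquinone- or hydroxyquinol-like and oxidise to quinones; all hydroxyls therefore stay masked until the last step. The difficulty lies in the four C–O–C bonds between electron-rich rings: the oxygens on C1 of rings B, C, D and E each sit between two oxygenated carbons, while their partner carbons carry one ortho oxygen (ring D C6, ring B C6) or none (ring C C4, ring A C1). The strategy rests on ring E, where C1 bears the ether oxygen and C2, C4 and C6 bear hydroxyls, which is the oxygenation pattern of a folded triketide. Ring E C1 corresponds to C6 of a 3,5-dioxohexanoate and ring E C2 to its ester carbon, so the E–D ether can be made as an alkyl aryl ether before ring E exists.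

## Retrosynthetic reasoning

Target 24 is traced to its undecamethyl ether 23 by cutting only the eleven O–CH3 bonds. Methyl ethers tolerate the strong bases, peracid, hot Ullmann conditions and hydrogenation used earlier. The four diaryl ether bonds are inert to Lewis-acid dealkylation, because halide cannot attack an aryl carbon.

In 23 the A–O–B ether is cut on the ring A side. The ring B C1 oxygen is flanked by methoxy (C2) and aryloxy (C6), so it can only serve as the nucleophile, phenol 21. Ring A C1 has two ortho hydrogens and is the natural electrophile, iodide 22, in an Ullmann-type coupling.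

The ring B C1 hydroxyl of 21 is traced to a formyl group in aldehyde 19, through formate 20 by peracid oxidation. The formyl group serves twice: in bromoaldehyde 18 it activates the neighbouring C6–Br bond for C–O formation, and afterwards it becomes the oxygen that ring B needs at C1. Cutting the ring B C6–O bond of 19 gives phenol 17 and 18. The cut is made on this side because ring C C1, with two ortho methoxy groups, cannot act as an electrophile.

The same reasoning is applied once more. Phenol 17 comes from aldehyde 15 through formate 16. Cutting the ring C C4–O bond of 15 gives the ring D phenol 13 and bromoaldehyde 14. In 14 the bromide is para to the formyl group and has hydrogen on both sides, which makes this the easiest of the three arylations.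

Phenol 13 comes from benzyl ether 12 by hydrogenolysis, and 12 from triol 11 by methylation of the three ring E hydroxyls. The benzyl group on the ring D C1 oxygen is the one temporary group of the route. It is orthogonal to methyl, so that this oxygen alone is released for the coupling with 14.

Triol 11 is opened at the C1–C2 bond of ring E to the diketo ester 9, through trione 10. The cut is made here because ring E is terminal and carries only hydroxyls besides the ether, so its carbons map cleanly onto a 3,5-dioxohexanoate. The forward reaction must make C6 of the chain attack the ester carbon rather than let the C5 enol oxygen do so. The E–D ether joins a di-ortho-oxygenated carbon to a carbon with an ortho oxygen. It is sterically the same class as the C–B ether, which the route makes by arylation; here the bond already exists in 9 as an sp3 C–O bond.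

Diketo ester 9 is cut between C4 and C5 into ester 6 and the dianion 8 of methyl acetoacetate 7. Acylation of the terminal carbon of 8 by an α-oxygenated ester is a standard way to such chains.

Ester 6 comes from phenol 5 by benzylation, 5 from aldehyde 3 through formate 4, and 3 from salicylaldehyde 1 and bromoacetate 2. The substitution of 1 fixes the regiochemistry of ring D. Its free hydroxyl (future ring D C6 oxygen) is alkylated first, and the adjacent formyl carbon then becomes the ring D C1 oxygen. The two vicinal oxygens are thus differentiated from the outset, and the methoxy groups end up at ring D C2 and C4.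

## Alternatives that were turned down

Alternative 1: Both C–O bonds at ring D are cut. Ring D becomes the dichloroarene ligand of the cationic cyclopentadienylruthenium complex [CpRu(1,2-dichloro-3,5-dimethoxybenzene)]PF6 A2 . In the forward key step the phenoxide of 2,4,6-trimethoxyphenol A3 displaces the chloride at ring D C6 of A2 . The ring C C4 phenoxide of the ABC phenol A4 then displaces the chloride at C1, and the ruthenium complex of the undecamethyl ether A1 results. Photolytic release of the metal from A1 and demethylation follow.
- For: the metal turns an electron-rich ring into an SNAr electrophile at low temperature. Both ethers of a congested ring are made without hot Ullmann chemistry. The assembly is convergent (E + D + ABC).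
- Against: the order of the two displacements rests only on the steric difference between a chloride flanked by Cl and H and one flanked by Cl and OMe, and the first nucleophile A3 is itself di-ortho-substituted. The second displacement occurs at a carbon now flanked by aryloxy and methoxy, on a ring made less electrophilic by the first aryloxy donor. Ruthenium is stoichiometric, and complexation and decomplexation add steps. A4 still contains the A–B and B–C ethers, so the hindered-ether problem is only moved.
- Comparison: on convergence and mildness at ring D this alternative is stronger. The chosen route instead fixes each oxygen of ring D through the substitution of aldehyde 1 rather than through selection between two similar leaving groups, uses no stoichiometric precious metal, and puts its risk on a small early intermediate.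

Alternative 2: Ring B is opened between C3 and C4, back to the 4-hydroxy-4-(1-methoxyvinyl)cyclobutenone A6 , which carries the CDE aryloxy group at C3. Heating A6 triggers electrocyclic opening of the four-membered ring, followed by 6π-electrocyclisation between the ketene carbon and the vinyl terminus. Tautomerisation then gives the BCDE hydroquinone A5 , with ring B C1–OH and C4–OH free and C2 methoxylated.
- For: the hindered C–O–B ether would arise by addition–elimination at a four-membered vinylogous ester, not by arylation. The thermal cascade needs no reagent and delivers the ring B oxygenation pattern regiospecifically.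
- Against: the CDE portion must exist first as a phenol, which is compound 17 of the chosen route, so the E–D and D–C bonds are untouched by this idea. A6 needs hydrogen at the carbon that becomes ring B C5, hence a more elaborate four-carbon building block and extra steps. A5 has two free hydroxyls that must be told apart, and it is an oxidation-prone hydroquinone. The A–B ether still needs arylation of a di-ortho-substituted phenol.
- Comparison: for the C–B bond alone this alternative is arguably stronger than the Ullmann coupling used here. It solves one ether at the cost of a longer fragment synthesis and a differentiation sequence. The chosen route instead offers a short, uniform sequence of standard operations from a single patterned aldehyde.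

Alternative 3: Ring C is cut at C1–C2 to the 2-pyrone A8 , which bears the DE aryloxy group at C4 and the AB aryloxymethyl group at C6. Mg(OMe)2 A9 opens the lactone of A8 to a methyl ester, and the aryloxymethyl carbon then attacks that ester (Claisen). This closes ring C to the nonamethyl compound A7 , with ring C C2–OH and C6–OH free; demethylation of A7 finishes.
- For: it uses the same folding logic as the chosen route but at the centre of the molecule. It joins two halves of similar size, makes two ethers without any arylation, and leaves the shortest endgame.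
- Against: in A8 and its ring-opened form C4 is a vinylogous carbonate, so alkoxide can add there and expel the DE phenoxide. The uncertain cyclisation is run on a late intermediate that already holds all five rings. Both halves must be made first, each with a hindered diaryl ether of its own.
- Comparison: on convergence and on step count after the key step this alternative is stronger. The chosen route tests the same reaction four steps from commercial material, on a chain whose C3 and C5 are ketones without a leaving group, so a failure costs little and can be bypassed.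

Key step: step 5

## Route

Step 1
Reactants: 1 2-hydroxy-4,6-dimethoxybenzaldehyde; 2 methyl bromoacetate
Product: 3 methyl 2-(2-formyl-3,5-dimethoxyphenoxy)acetate
Conditions: K2CO3, acetone, 56 °C
Reagents that add atoms: none
Why: Williamson ether synthesis of a salicylaldehyde phenoxide with an α-bromo ester; the mild carbonate base at acetone reflux stops at O-alkylation, before the aldol closure to a benzofuran that stronger bases or higher temperatures would cause.

Step 2
Reactants: 3 methyl 2-(2-formyl-3,5-dimethoxyphenoxy)acetate
Product: 5 methyl 2-(2-hydroxy-3,5-dimethoxyphenoxy)acetate, via aryl formate 4 (not isolated)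
Conditions: mCPBA, CH2Cl2, 0 °C to rt; then K2CO3 (cat.), MeOH, 0 °C
Reagents that add atoms: mCPBA, OOC(=O)c1cccc(Cl)c1
Why: Baeyer–Villiger (Dakin-type) oxidation; the trioxygenated aryl group migrates far better than hydrogen, and the formate is removed by transesterification. Methanol as solvent keeps the hydroxy ester open, since a benzodioxinone lactone would be re-opened by methanolysis.

Step 3
Reactants: 5 methyl 2-(2-hydroxy-3,5-dimethoxyphenoxy)acetate
Product: 6 methyl 2-[2-(benzyloxy)-3,5-dimethoxyphenoxy]acetate
Conditions: BnBr, K2CO3, DMF, rt
Reagents that add atoms: benzyl bromide, BrCc1ccccc1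
Why: Williamson benzylation of the phenoxide; intermolecular alkylation by the reactive benzylic bromide at room temperature outruns lactonisation onto the neighbouring ester.

Step 4
Reactants: 6 methyl 2-[2-(benzyloxy)-3,5-dimethoxyphenoxy]acetate; 7 methyl acetoacetate
Product: 9 methyl 6-[2-(benzyloxy)-3,5-dimethoxyphenoxy]-3,5-dioxohexanoate, via dilithium dianion of methyl acetoacetate 8 (not isolated)
Conditions: 7 (3 equiv), LiN(iPr)2 (6 equiv), THF, 0 °C; then 6, −78 to 0 °C; cold aq. HCl
Reagents that add atoms: none
Why: Claisen acylation of an acetoacetate dianion at its terminal carbon (Huckin–Weiler type) by an α-oxygenated, hence activated, ester. Excess dianion is used because the product diketo ester is deprotonated as it forms.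

Step 5
Reactants: 9 methyl 6-[2-(benzyloxy)-3,5-dimethoxyphenoxy]-3,5-dioxohexanoate
Product: 11 2-[2-(benzyloxy)-3,5-dimethoxyphenoxy]benzene-1,3,5-triol, via 2-aryloxycyclohexane-1,3,5-trione 10 (not isolated)
Conditions: NaOMe (5 equiv), MeOH, 0.02 M, 65 °C, Ar; then aq. HCl, 0 °C
Reagents that add atoms: none
Why: Methoxide converts 9 into its enolates, and proton exchange in methanol gives access to the minor anion in which the C5 ketone is enolised toward C6 (the aryloxy-bearing methylene, the most acidic carbon outside the two 1,3-dicarbonyl methylenes) while C2 is protonated and the ester stays electrophilic. C6 then attacks the ester carbon C1 in an intramolecular Claisen (Dieckmann-type) condensation, a 6-(enolendo)-exo-trig closure that is favoured for enolates; it forms the C1–C2 bond of ring E and expels methoxide. Trione 10 does not persist: three enolisations give the benzene ring, and the triol is held as its phenoxide, which makes the sequence irreversible. The closest known reaction type is the base-mediated Claisen cyclisation of 3,5-dioxohexanoate and 3,5,7-trioxoalkanoate esters to phloroglucinols, the laboratory counterpart of triketide folding. No stereocentre is formed. The selectivity needed is carbon acylation by C6 over oxygen acylation by the C5 enol, which would give a 6-(aryloxymethyl)-4-hydroxy-2-pyrone; excess methoxide in methanol reopens that lactone to the chain, whereas ring E, once aromatic, cannot revert. The aryloxy group lowers the pKa of C6 and, being a poor leaving group next to the ketone, stays in place; high dilution suppresses bimolecular aldol condensation of the diketo ester.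

Step 6
Reactants: 11 2-[2-(benzyloxy)-3,5-dimethoxyphenoxy]benzene-1,3,5-triol
Product: 12 2-[2-(benzyloxy)-3,5-dimethoxyphenoxy]-1,3,5-trimethoxybenzene
Conditions: Me2SO4, K2CO3, acetone, 56 °C
Reagents that add atoms: dimethyl sulfate, COS(=O)(=O)OC
Why: Williamson O-methylation of the three phenols; the hard sulfate electrophile with carbonate in an aprotic solvent favours oxygen over ring-carbon methylation of the phloroglucinol.

Step 7
Reactants: 12 2-[2-(benzyloxy)-3,5-dimethoxyphenoxy]-1,3,5-trimethoxybenzene
Product: 13 2,4-dimethoxy-6-(2,4,6-trimethoxyphenoxy)phenol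
Conditions: H2 (1 atm), 10% Pd/C, EtOAc–MeOH, rt
Reagents that add atoms: none
Why: Catalytic hydrogenolysis of the benzyl ether; methyl and diaryl ethers are untouched, so only the ring D C1 oxygen is released.

Step 8
Reactants: 13 2,4-dimethoxy-6-(2,4,6-trimethoxyphenoxy)phenol; 14 4-bromo-2,6-dimethoxybenzaldehyde
Product: 15 4-[2,4-dimethoxy-6-(2,4,6-trimethoxyphenoxy)phenoxy]-2,6-dimethoxybenzaldehyde
Conditions: CuI (10 mol %), picolinic acid (20 mol %), K3PO4, DMSO, 90 °C, Ar
Reagents that add atoms: none
Why: Ullmann-type CuI-catalysed diaryl ether synthesis under conditions developed for ortho-substituted phenols. The bromide of 14 has hydrogen on both sides and is activated by the para formyl group, so only the phenol partner is hindered.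

Step 9
Reactants: 15 4-[2,4-dimethoxy-6-(2,4,6-trimethoxyphenoxy)phenoxy]-2,6-dimethoxybenzaldehyde
Product: 17 4-[2,4-dimethoxy-6-(2,4,6-trimethoxyphenoxy)phenoxy]-2,6-dimethoxyphenol, via aryl formate 16 (not isolated)
Conditions: mCPBA (1.1 equiv), CH2Cl2, 0 °C; then K2CO3 (cat.), MeOH, 0 °C, Ar
Reagents that add atoms: mCPBA, OOC(=O)c1cccc(Cl)c1
Why: Baeyer–Villiger (Dakin-type) oxidation of a 2,6-dimethoxybenzaldehyde, where aryl migration is strongly favoured. A near-stoichiometric amount of peracid at 0 °C and methanolysis under argon protect the oxidisable para-aryloxyphenol.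

Step 10
Reactants: 17 4-[2,4-dimethoxy-6-(2,4,6-trimethoxyphenoxy)phenoxy]-2,6-dimethoxyphenol; 18 2-bromo-4,6-dimethoxybenzaldehyde
Product: 19 2-{4-[2,4-dimethoxy-6-(2,4,6-trimethoxyphenoxy)phenoxy]-2,6-dimethoxyphenoxy}-4,6-dimethoxybenzaldehyde
Conditions: CuI (20 mol %), picolinic acid (40 mol %), K3PO4, DMSO, 100 °C, Ar
Reagents that add atoms: none
Why: Ullmann-type diaryl ether synthesis; the ortho formyl group of 18 both withdraws electron density from the C–Br carbon and can direct copper to it, which offsets the hindrance of the 2,6-dimethoxyphenoxide.

Step 11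
Reactants: 19 2-{4-[2,4-dimethoxy-6-(2,4,6-trimethoxyphenoxy)phenoxy]-2,6-dimethoxyphenoxy}-4,6-dimethoxybenzaldehyde
Product: 21 2-{4-[2,4-dimethoxy-6-(2,4,6-trimethoxyphenoxy)phenoxy]-2,6-dimethoxyphenoxy}-4,6-dimethoxyphenol, via aryl formate 20 (not isolated)
Conditions: mCPBA (1.1 equiv), CH2Cl2, 0 °C; then K2CO3 (cat.), MeOH, 0 °C, Ar
Reagents that add atoms: mCPBA, OOC(=O)c1cccc(Cl)c1
Why: Second Baeyer–Villiger (Dakin-type) oxidation; the formyl carbon of ring B, flanked by methoxy and aryloxy, is converted to the C1 oxygen by preferential aryl migration.

Step 12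
Reactants: 21 2-{4-[2,4-dimethoxy-6-(2,4,6-trimethoxyphenoxy)phenoxy]-2,6-dimethoxyphenoxy}-4,6-dimethoxyphenol; 22 1-iodo-3,5-dimethoxybenzene
Product: 23 1-{4-[2,4-dimethoxy-6-(2,4,6-trimethoxyphenoxy)phenoxy]-2,6-dimethoxyphenoxy}-2-(3,5-dimethoxyphenoxy)-3,5-dimethoxybenzene
Conditions: CuI (20 mol %), picolinic acid (40 mol %), K3PO4, DMSO, 90 °C, Ar
Reagents that add atoms: none
Why: Ullmann-type diaryl ether synthesis of a hindered phenol with an unhindered aryl iodide whose methoxy groups are meta to iodine and so do not deactivate the C–I bond.

Step 13
Reactants: 23 1-{4-[2,4-dimethoxy-6-(2,4,6-trimethoxyphenoxy)phenoxy]-2,6-dimethoxyphenoxy}-2-(3,5-dimethoxyphenoxy)-3,5-dimethoxybenzene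
Product: 24 5-{2-[4-[2,4-dihydroxy-6-(2,4,6-trihydroxyphenoxy)phenoxy]-2,6-dihydroxyphenoxy]-4,6-dihydroxyphenoxy}benzene-1,3-diol (CNP0018313.0)
Conditions: BBr3 (excess), CH2Cl2, −78 °C to rt; then MeOH and H2O, 0 °C, Ar
Reagents that add atoms: none
Why: Lewis-acid demethylation of aryl methyl ethers; bromide attacks only the methyl carbons, so the four diaryl ether bonds survive. The free polyphenol is handled under argon.

## Compound list

1 | 2-hydroxy-4,6-dimethoxybenzaldehyde | COc1cc(O)c(C=O)c(OC)c1 | starting material
2 | methyl bromoacetate | COC(=O)CBr | starting material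
3 | methyl 2-(2-formyl-3,5-dimethoxyphenoxy)acetate | COC(=O)COc1cc(OC)cc(OC)c1C=O | intermediate
4 | methyl 2-[2-(formyloxy)-3,5-dimethoxyphenoxy]acetate | COC(=O)COc1cc(OC)cc(OC)c1OC=O | intermediate
5 | methyl 2-(2-hydroxy-3,5-dimethoxyphenoxy)acetate | COC(=O)COc1cc(OC)cc(OC)c1O | intermediate
6 | methyl 2-[2-(benzyloxy)-3,5-dimethoxyphenoxy]acetate | COC(=O)COc1cc(OC)cc(OC)c1OCc1ccccc1 | intermediate
7 | methyl acetoacetate | COC(=O)CC(C)=O | starting material
8 | dilithium dianion of methyl acetoacetate | [Li+].[Li+].COC(=O)[CH-]C(=O)[CH2-] | intermediate
9 | methyl 6-[2-(benzyloxy)-3,5-dimethoxyphenoxy]-3,5-dioxohexanoate | COC(=O)CC(=O)CC(=O)COc1cc(OC)cc(OC)c1OCc1ccccc1 | intermediate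
10 | 2-[2-(benzyloxy)-3,5-dimethoxyphenoxy]cyclohexane-1,3,5-trione | O=C1CC(=O)C(Oc2cc(OC)cc(OC)c2OCc2ccccc2)C(=O)C1 | intermediate
11 | 2-[2-(benzyloxy)-3,5-dimethoxyphenoxy]benzene-1,3,5-triol | Oc1cc(O)c(Oc2cc(OC)cc(OC)c2OCc2ccccc2)c(O)c1 | intermediate
12 | 2-[2-(benzyloxy)-3,5-dimethoxyphenoxy]-1,3,5-trimethoxybenzene | COc1cc(OC)c(Oc2cc(OC)cc(OC)c2OCc2ccccc2)c(OC)c1 | intermediate
13 | 2,4-dimethoxy-6-(2,4,6-trimethoxyphenoxy)phenol | COc1cc(OC)c(Oc2cc(OC)cc(OC)c2O)c(OC)c1 | intermediate
14 | 4-bromo-2,6-dimethoxybenzaldehyde | COc1cc(Br)cc(OC)c1C=O | starting material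
15 | 4-[2,4-dimethoxy-6-(2,4,6-trimethoxyphenoxy)phenoxy]-2,6-dimethoxybenzaldehyde | COc1cc(OC)c(Oc2cc(OC)cc(OC)c2Oc2cc(OC)c(C=O)c(OC)c2)c(OC)c1 | intermediate
16 | 4-[2,4-dimethoxy-6-(2,4,6-trimethoxyphenoxy)phenoxy]-2,6-dimethoxyphenyl formate | COc1cc(OC)c(Oc2cc(OC)cc(OC)c2Oc2cc(OC)c(OC=O)c(OC)c2)c(OC)c1 | intermediate
17 | 4-[2,4-dimethoxy-6-(2,4,6-trimethoxyphenoxy)phenoxy]-2,6-dimethoxyphenol | COc1cc(OC)c(Oc2cc(OC)cc(OC)c2Oc2cc(OC)c(O)c(OC)c2)c(OC)c1 | intermediate
18 | 2-bromo-4,6-dimethoxybenzaldehyde | COc1cc(Br)c(C=O)c(OC)c1 | starting material
19 | 2-{4-[2,4-dimethoxy-6-(2,4,6-trimethoxyphenoxy)phenoxy]-2,6-dimethoxyphenoxy}-4,6-dimethoxybenzaldehyde | COc1cc(OC)c(Oc2cc(OC)cc(OC)c2Oc2cc(OC)c(Oc3cc(OC)cc(OC)c3C=O)c(OC)c2)c(OC)c1 | intermediate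
20 | 2-{4-[2,4-dimethoxy-6-(2,4,6-trimethoxyphenoxy)phenoxy]-2,6-dimethoxyphenoxy}-4,6-dimethoxyphenyl formate | COc1cc(OC)c(Oc2cc(OC)cc(OC)c2Oc2cc(OC)c(Oc3cc(OC)cc(OC)c3OC=O)c(OC)c2)c(OC)c1 | intermediate
21 | 2-{4-[2,4-dimethoxy-6-(2,4,6-trimethoxyphenoxy)phenoxy]-2,6-dimethoxyphenoxy}-4,6-dimethoxyphenol | COc1cc(OC)c(Oc2cc(OC)cc(OC)c2Oc2cc(OC)c(Oc3cc(OC)cc(OC)c3O)c(OC)c2)c(OC)c1 | intermediate
22 | 1-iodo-3,5-dimethoxybenzene | COc1cc(I)cc(OC)c1 | starting material
23 | 1-{4-[2,4-dimethoxy-6-(2,4,6-trimethoxyphenoxy)phenoxy]-2,6-dimethoxyphenoxy}-2-(3,5-dimethoxyphenoxy)-3,5-dimethoxybenzene (undecamethyl ether of the target) | COc1cc(OC)c(Oc2cc(OC)cc(OC)c2Oc2cc(OC)c(Oc3cc(OC)cc(OC)c3Oc3cc(OC)cc(OC)c3)c(OC)c2)c(OC)c1 | intermediate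
24 | 5-{2-[4-[2,4-dihydroxy-6-(2,4,6-trihydroxyphenoxy)phenoxy]-2,6-dihydroxyphenoxy]-4,6-dihydroxyphenoxy}benzene-1,3-diol (CNP0018313.0) | Oc1cc(O)cc(Oc2c(O)cc(O)cc2Oc2c(O)cc(Oc3c(O)cc(O)cc3Oc3c(O)cc(O)cc3O)cc2O)c1 | target

## Step count and least certain steps

Total: 13 steps. Longest linear sequence: 13 steps from aldehyde 1; compounds 2, 7, 14, 18 and 22 are bought and enter directly.

Step 5 (key step) is the least certain. Three processes can divert it.
- Under methoxide the two 1,3-dicarbonyl methylenes ionise first. Closure through the C5 enol oxygen to the 4-hydroxy-2-pyrone is then kinetically easier than closure through the minor C6 carbanion.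
- Methoxide can add to the aryloxy-activated C5 ketone and fragment the chain by retro-Claisen cleavage back to ester 6 and methyl acetoacetate.
- The diketo ester can condense with itself.

Fallback: ring E is not folded but bought. The route sets out from bromoaldehyde 18, which is coupled with 2,4,6-trimethoxyphenol F1 under the CuI/picolinic acid conditions of step 10 to give 2,4-dimethoxy-6-(2,4,6-trimethoxyphenoxy)benzaldehyde F2 . Peracid oxidation of F2 gives 2,4-dimethoxy-6-(2,4,6-trimethoxyphenoxy)phenyl formate F3 , and methanolysis of F3 gives phenol 13, where the route is rejoined. This is the aldehyde-assisted arylation already used for the C–B ether, so it adds no new reaction type.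

Step 4 may suffer from proton transfer instead of addition. The strongly basic dianion can enolise ester 6 at its aryloxy-bearing methylene, and the product quenches dianion as it forms. The diketo ester may also lactonise during acidic work-up. Fallback: ester 6 is converted with N,O-dimethylhydroxylamine hydrochloride and i-PrMgCl in THF into 2-[2-(benzyloxy)-3,5-dimethoxyphenoxy]-N-methoxy-N-methylacetamide F4 . The chelated tetrahedral adduct of F4 with dianion 8 holds until the quench and releases 9 only then, returning to the route at 9.

Step 10 joins a di-ortho-substituted phenoxide to an ortho-substituted bromide. Slow C–O bond formation at copper would leave time for reductive loss of bromine from 18 and for oxidative degradation of the para-aryloxyphenoxide of 17. Fallback: from 17, an uncatalysed SNAr reaction with 2-fluoro-4,6-dimethoxybenzaldehyde F5 (Cs2CO3, DMSO, 110–120 °C) replaces the metal-mediated step by addition–elimination at a small fluoride ortho to the formyl group. It returns to the route at 19.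

Step 12 may turn over poorly because phenoxide 21 is large and flanked on both sides, so that reduction or homocoupling of iodide 22 competes. Fallback: from 21, a Chan–Lam–Evans oxidative coupling with 3,5-dimethoxyphenylboronic acid F6 (Cu(OAc)2, pyridine, 4 Å molecular sieves, CH2Cl2, air, rt) forms the same bond at room temperature through an aryl–copper species made by transmetallation rather than by oxidative addition. It returns to the route at 23.

Step 13 may stop short of complete cleavage, since boron chelates between neighbouring oxygens slow the later demethylations. The free polyphenol may also be lost to oxidation during aqueous isolation and chromatography. Fallback: from 23, the crude product of the BBr3 treatment is acetylated (Ac2O, pyridine) to the undecaacetate of the target F7 . The acetate F7 is stable and can be purified on silica; under-demethylated fractions are separated and resubmitted. Acid methanolysis (HCl generated from acetyl chloride in degassed MeOH) then releases 24.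

## Further compounds

F1 | step 5 | 2,4,6-trimethoxyphenol | COc1cc(OC)c(O)c(OC)c1
F2 | step 5 | 2,4-dimethoxy-6-(2,4,6-trimethoxyphenoxy)benzaldehyde | COc1cc(OC)c(Oc2cc(OC)cc(OC)c2C=O)c(OC)c1
F3 | step 5 | 2,4-dimethoxy-6-(2,4,6-trimethoxyphenoxy)phenyl formate | COc1cc(OC)c(Oc2cc(OC)cc(OC)c2OC=O)c(OC)c1
F4 | step 4 | 2-[2-(benzyloxy)-3,5-dimethoxyphenoxy]-N-methoxy-N-methylacetamide | CON(C)C(=O)COc1cc(OC)cc(OC)c1OCc1ccccc1
F5 | step 10 | 2-fluoro-4,6-dimethoxybenzaldehyde | COc1cc(F)c(C=O)c(OC)c1
F6 | step 12 | 3,5-dimethoxyphenylboronic acid | COc1cc(OC)cc(B(O)O)c1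
F7 | step 13 | undecaacetate of the target | CC(=O)Oc1cc(OC(C)=O)cc(Oc2c(OC(C)=O)cc(OC(C)=O)cc2Oc2c(OC(C)=O)cc(Oc3c(OC(C)=O)cc(OC(C)=O)cc3Oc3c(OC(C)=O)cc(OC(C)=O)cc3OC(C)=O)cc2OC(C)=O)c1
A1 | alternative 1 | [CpRu(undecamethyl ether of the target)]PF6, ruthenium on ring D | COc1cc(OC)cc(Oc2c(OC)cc(OC)cc2Oc2c(OC)cc(Oc3c(OC)cc(OC)cc3Oc3c(OC)cc(OC)cc3OC)cc2OC)c1.[Ru+2].c1cc[cH-]c1.F[P-](F)(F)(F)(F)F
A2 | alternative 1 | [CpRu(1,2-dichloro-3,5-dimethoxybenzene)]PF6 | COc1cc(OC)c(Cl)c(Cl)c1.[Ru+2].c1cc[cH-]c1.F[P-](F)(F)(F)(F)F
A3 | alternative 1 | 2,4,6-trimethoxyphenol | COc1cc(OC)c(O)c(OC)c1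
A4 | alternative 1 | ABC phenol, 4-[2-(3,5-dimethoxyphenoxy)-3,5-dimethoxyphenoxy]-3,5-dimethoxyphenol | COc1cc(OC)cc(Oc2c(OC)cc(OC)cc2Oc2c(OC)cc(O)cc2OC)c1
A5 | alternative 2 | BCDE hydroquinone (ring B C1–OH and C4–OH free, C2 methoxy) | Oc1cc(OC)c(O)c(Oc2c(OC)cc(Oc3c(OC)cc(OC)cc3Oc3c(OC)cc(OC)cc3OC)cc2OC)c1
A6 | alternative 2 | racemic 4-hydroxy-4-(1-methoxyvinyl)-3-(CDE-aryloxy)cyclobut-2-en-1-one | C=C(OC)C1(O)C(=O)C=C1Oc1c(OC)cc(Oc2c(OC)cc(OC)cc2Oc2c(OC)cc(OC)cc2OC)cc1OC
A7 | alternative 3 | nonamethyl ether of the target with ring C C2–OH and C6–OH free | COc1cc(OC)cc(Oc2c(OC)cc(OC)cc2Oc2c(O)cc(Oc3c(OC)cc(OC)cc3Oc3c(OC)cc(OC)cc3OC)cc2O)c1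
A8 | alternative 3 | 4-(DE-aryloxy)-6-(AB-aryloxymethyl)-2H-pyran-2-one | O=C1C=C(Oc2c(OC)cc(OC)cc2Oc2c(OC)cc(OC)cc2OC)C=C(COc2cc(OC)cc(OC)c2Oc2cc(OC)cc(OC)c2)O1
A9 | alternative 3 | magnesium methoxide, Mg(OMe)2 | C[O-].C[O-].[Mg+2]
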